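The readings were generated by integration from invented constants; noise was put on by code.

At one temperature, over 160 min, the spring run slowed from 0.165 mM min⁻¹ (between 22 min and 65 min) to 0.0663 mM min⁻¹ (between 130 min and 160 min), with 17.56 mM of target read from 75.0 mM of substrate.

| setting | winter | summer | spring | autumn | dusk |
|---|---|---|---|---|---|
| substrate | 50.0 mM | 25.0 mM | 75.0 mM | 50.0 mM | 200 mM |
| reagent | 125 mM | 100 mM | 125 mM | 380 mM | 500 mM |
| catalyst | 2.50 mM | 2.50 mM | 2.50 mM | 2.50 mM | 2.50 mM |
| time |  |  |  |  | 160 min |

| run | time / min | [target] / mM |
|---|---|---|
| winter run | 7.1 | 0.03 |
| winter run | 22 | 1.54 |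
| winter run | 41 | 3.72 |
| winter run | 65 | 7.16 |
| winter run | 93 | 10.09 |
| winter run | 130 | 12.61 |
| winter run | 160 | 13.75 |
| summer run | 7.1 | 0.21 |
| summer run | 22 | 0.86 |
| summer run | 41 | 2.17 |
| summer run | 65 | 3.81 |
| summer run | 93 | 5.67 |
| summer run | 130 | 7.02 |
| summer run | 160 | 7.40 |
| spring run | 7.1 | 0 |
| spring run | 22 | 1.37 |
| spring run | 41 | 4.57 |
| spring run | 65 | 8.46 |
| spring run | 93 | 12.37 |
| spring run | 130 | 15.57 |
| spring run | 160 | 17.56 |
| autumn run | 7.1 | 0.23 |
| autumn run | 22 | 2.03 |
| autumn run | 41 | 5.77 |
| autumn run | 65 | 10.49 |
| autumn run | 93 | 14.27 |
| autumn run | 130 | 16.75 |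
| autumn run | 160 | 17.50 |

(standard deviation of a reading: 0.2 mM)

- the exponent of [substrate] in the starting rate at the charge of the winter run (at the point where two percent of the substrate have become target) (one fixed amount of target, the same in the runs compared)
- the exponent of [reagent] in the starting rate at the charge of the winter run (at the point where two percent of the substrate have become target)
- target in the dusk run at 160 min, as a share of the substrate charged

- Overall: substrate + reagent -> target, with catalyst as catalyst.
- Constant volume, constant temperature.
- A reading of a species includes what of it is bound.
- "The second partner" is reagent.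
- An order is taken over about fifteen percent of the charge, up and down.

My reckoning for the dusk run went in steps.

1. I took the fade as a first-order loss of target under steady formation, and I read its constant in the spring run, whose substrate charge is the highest of the 4 earlier runs. The two slopes differ by the loss on the difference in mean [target], so the reading is k = 0.00846 min⁻¹.

2. I solved both ends. On that picture, target rises early at the formation rate f and levels late at f/k. Joined, [target] at time t is f·t times the survival share, the fraction of target made evenly over t that still stands at t, (1 − exp(−kt))/(kt). At 160 min it is 54.8%.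

3. Slope plus loss gives f: 0.167 mM min⁻¹ in the winter run and 0.206 mM min⁻¹ in the spring run. I assumed two steps in series, one with each partner, so that 1/f = a/[substrate] + b/[reagent]. These two runs give a = 169 min and b = 324 min. As a check, the law gives 0.236 mM min⁻¹ for the autumn run, whose slope and loss give 0.250 mM min⁻¹. For the dusk run it gives 0.670 mM min⁻¹, so 107 mM made by 160 min.

4. The bracket follows. On this estimate of f, with nothing lost, I put the dusk run at 53.6% of its charge. With all of it made at the start and aged the whole time, I put it at 13.8%. Made evenly, it stands at 29.4%, the figure I would commit to.

The forecast, which said of the fade “so the catalyst is probably dying”, gave 0.6 and 0.5 for the orders and 20% for the dusk run. Its yield lies inside my bracket but below my figure.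

The simulation gave orders of 0.36 and 0.35, and 28.3% for the dusk run, inside the bracket and 8.3 percentage points above the forecast.

    active catalyst + substrate ⇌ catalyst-substrate complex (3.870 M⁻¹ min⁻¹, 0.01716 min⁻¹)
    catalyst-substrate complex + reagent → target + active catalyst (1.524 M⁻¹ min⁻¹)
    catalyst → active catalyst (0.04068 min⁻¹)
    target → decomposed product (0.008520 min⁻¹)

The step from target to decomposed product lowers the dusk figure: without it the dusk run holds 50.7% of its charge at 160 min, and with it 28.3%. The survival share of 54.8% applied to that first figure gives 27.8%. Divided by the same share, which supposes even making, the 7.40 mM read in the summer run at 160 min stand for about 13.5 mM of target made from 25.0 mM of substrate.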